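1. I looked first for one rate constant and found that it didn't serve. A first-order constant, pseudo-first-order included, gives the same percentage at any charge, yet at 2.50 min the winter run held 49.0% target and the noon run 68.4%.

| setting | winter | noon | flask |
|---|---|---|---|
| starting material | 0.15 M | 0.60 M | 0.30 M |
| remark | run made earlier | run made earlier |  |
| time |  |  | 2.5 min |

| run | time / min | target / % | isomer of the product / % |
|---|---|---|---|
| winter | 0.333 | 5.4 | 0.3 |
| winter | 0.833 | 21.2 | 3.0 |
| winter | 1.50 | 36.6 | 6.2 |
| winter | 2.50 | 49.0 | 10.3 |
| noon | 0.667 | 16.4 | 2.3 |
| noon | 1.33 | 40.5 | 6.2 |
| noon | 2.00 | 58.3 | 7.9 |
| noon | 2.50 | 68.4 | 8.3 |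

(scatter of a reading: 0.5 percentage points)

- the target in the flask at 2.5 min, as a percentage of the starting material charged
- the isomer of the product in the flask at 2.5 min, as a percentage of the starting material charged

- a reading or a percentage of target counts all its forms, free or not

2. So I counted the fraction left, not the fraction made. The unfinished share is whatever was charged that is neither target nor isomer of the product. At 2.50 min it was 40.7% in the winter run and 23.3% in the noon run.

3. These were my two extreme versions: the flask as lean as winter and the flask as rich as noon. Its charge of 0.30 M is more than winter's and less than noon's, so I placed its unfinished share between them.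

4. I assumed that each doubling of charge multiplied the unfinished share by the same factor, so I took the step from winter to noon, two doublings, as two equal factors. The doubling factor, the number by which one doubling of the charge multiplies the unfinished share at this time, read from these two runs as 0.757.

5. The flask is one doubling above winter, so I expected 30.8% unfinished. Taking the isomer of the product at the geometric mean, 9.25%, left 60.0% target.

6. The forecast said 58% target (54% to 62.5%) and 9.4% isomer of the product (8.2% to 10.8%): “I interpolate in log concentration”. My target stood above its figure.

7. The flask gave 60.8% target and 9.43% isomer of the product, so its unfinished share was 29.8%.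

    starting material → intermediate (k = 0.0230 s⁻¹)
    intermediate ⇌ target (K = 1.30, k = 0.0180 s⁻¹)
    intermediate ⇌ isomer of the product (K = 81.0, k = 0.00180 s⁻¹)
    crystals ⇌ target, rate k4*(cs4 - [target]) while solid is left; crystals form when [target] > cs4 (solubility = 0.0580 M, k = 0.740 s⁻¹)

At 2.50 min, with each step taken net, dissolved target in the flask was made 0.979 times as fast as it was used up, going into crystals counted as use. The flask then held 41.1% crystals, counted within its target, and 26.6% intermediate, counted in its unfinished share. For a neighbouring flask charged at 0.75 M, the doubling factor gave 21.3% unfinished, and that flask stood at 22.6%.

The numbers in the tables were computed for substances that don't exist, and the scatter is random.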